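## Structural features

The target joins three ring systems through two adjacent spiro atoms. Ring A is a 4,4-dimethylcyclohexene-1,5-dione whose C1 carbonyl, C2 methyl and C3 methoxy group form a vinylogous methyl ester; it shares C6 with a cyclopentane (C6–C10), which shares C10 with C2 of a 6,6-dimethylbicyclo[3.1.1]heptane (C10–C16, the pinane unit). C6, C7 and C10 are contiguous stereocentres on the five-membered ring, C6 and C10 being vicinal quaternary carbons, and C10 is bonded to the bridgehead stereocentre C15, which with C13 comes from the terpene. In the required diastereomer C6 lies syn and C9 anti to the CMe2 bridge C16, and the isopropyl group on C7 sits on the cyclopentane face that holds C11 and the C1 carbonyl, opposite to C15 and the C5 carbonyl. Fragile elements are the strained cyclobutane of the pinane unit (cationic rearrangement in strong acid), the enol ether (acid hydrolysis) and the two non-enolisable 1,3-dicarbonyl junctions at C6 and C4 (retro-Claisen cleavage by nucleophilic bases). The real difficulty is the pair of vicinal quaternary spiro centres together with C7, none of which can be corrected once ring A is closed, plus the need to methylate the C3 oxygen and not the C1 oxygen. The key step exploits that C10, C9, C8 and C6 map onto a cyclobutanone available from the exocyclic C10=C6 alkene of a pinane and a ketene, while C7 with its isopropyl group is a single carbon between C8 and C6 that a diazoalkane can insert; the temporary C8 carbonyl makes C7 epimerisable and two chlorines on C9 decide the side of insertion.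

## Logic of the disconnections

31 ⇒ 30. The O–CH3 bond on the C3 oxygen is cut. The enol ether is the most acid-labile group, so it is made last. This leaves 30, whose ring A carries only enolised carbonyl groups. The forward step must alkylate the oxygen on C3, not the one on C1 and not C2.

30 ⇒ 29. The C1–C2 bond is cut. In 29, C2 is the only carbon with acidic hydrogen, so the closure has one possible course. Ring A opens to a chain on C6 with both quaternary carbons C4 and C6 already in place. The forward step needs a non-nucleophilic base (C6 and C4 are retro-Claisen-prone junctions) and must close onto a shielded ester.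

29 ⇒ 21 + 27 (through 28). The C5–C6 bond is cut. Forming it late lets the isopropyl group on C7 direct the configuration of the quaternary C6. The molecule falls into a seven-carbon acyl unit and a spiro monoester with one quaternary carbon fewer. The forward step must acylate a crowded enolate on carbon, from the face anti to isopropyl.

27 ⇒ 25 ⇒ 22 + 23 (through 26 and 24). The C–Cl bond is traced back to an ester C–O bond and the C3–C4 bond is cut. A fully substituted ester enolate can only be acylated once, so the piece assembles cleanly. Two commercial three- and four-carbon units result. The forward steps need C-acylation and cold handling of 26, which can lose CO2.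

21 ⇒ 20 ⇒ 19. The ester O–CH3 bond is cut and C1 is returned to the alcohol level. An ester on C6 would make the alkene too electron-poor for the cycloaddition, whereas a CH2O arm tolerates ketene, diazoalkane, zinc and hydrazine. The arm becomes a spectator for six steps. The forward steps need oxidation of a hindered primary alcohol.

19 ⇒ 17 (through 18). A carbonyl is reinstated on C8 and a silyl group on the arm oxygen. The C8 carbonyl is what a ring enlargement leaves behind and is the handle that makes C7 correctable. This connects the saturated cyclopentane to ketone chemistry. The forward step must reduce a hindered ketone completely to CH2.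

17 ⇒ 16. Two C–Cl bonds are reinstated on C9. They are the regiochemical control element of the ring enlargement and the signature of a halogenated ketene. Nothing is lost in simplicity, since they come with the ketene. The forward step must remove both reductively and leave C7 trans to the C6 arm.

16 ⇒ 11 + 15. The C6–C7 and C7–C8 bonds are cut and C7 with its isopropyl group leaves as a one-carbon unit. A cyclopentanone with a substituted α-carbon is the homologue of a cyclobutanone. One ring size and one stereocentre fewer remain, and the four-membered ketone is a ketene–alkene adduct. The forward step must migrate C6, not C9, and stop after one insertion.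

15 ⇒ 13 ⇒ 12 (through 14). The C=N2 unit is traced back to a sulfonylhydrazone C=N bond and then to the aldehyde C=O. The hydrazone is a storable precursor of an unstable reagent. The reagent reduces to a commodity aldehyde. The forward step must release the diazoalkane without letting it lose nitrogen.

11 ⇒ 8 + 10 (10 from 9). The C9–C10 and C6–C8 bonds are cut. Both belong to one cycloaddition that creates the quaternary C10 on the open face of the pinane. The spiro ketone falls into a trisubstituted exocyclic alkene and a two-carbon unit. The forward step must attack anti to C16, and 8 must be the Z isomer so that the arm ends cis to C15.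

8 ⇒ 7 ⇒ 6 ⇒ 3 + 4 (through 5). The Si–O bond is cut, C1 is returned to the ester level, and the C10=C6 bond is cut. Olefination of a ketone is the most direct way to add C6 and C1. A terpene ketone and a phosphonate remain. The forward sequence must supply the Z alkene.

3 ⇒ 1 (through 2). The C10=O bond is traced back to the exocyclic C10=CH2 bond. The hydrocarbon is the commercial carrier of C13 and C15 in the right absolute configuration. The demand is an oxidative cleavage under neutral conditions that spares the cyclobutane.

## Other disconnections considered

Alternative 1: The cut is the C5–C6 bond of ring A.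
- Forward: the open-chain 1,3-diketone ester A2 (C6 still bearing hydrogen, C1/C3 as the diketone) is deprotonated twice, at C2 and then at C6. The C6 carbanion attacks the C5 ester in a six-membered closure to give A1, which is identical with 30.
- In its favour: the most crowded bond of the molecule is made intramolecularly, its side-chain building block needs no acid chloride, and C6 is set by closure anti to isopropyl, the same control element as in the chosen plan.
- Against it: the second deprotonation must occur at a tertiary, shielded carbon of an already anionic diketone; the chain has to be attached to C1 by aldol addition and oxidation; and it does not say how the cyclopentane with C7 and C10 is made.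
- Comparison: for forming C5–C6 it is probably the better solution (intramolecular against intermolecular at a quaternary carbon) and its side branch is shorter. The chosen plan has the more dependable enolisation in its ring closure (one unhindered CH2 in 29). Main-chain step counts are equal and the O-methylation problem is identical. It is therefore kept as the fallback for step 15.

Alternative 2: The cuts are C9–C10 and C6–C7.
- Forward: the alkylidene malonate A4 (from 3 by Knoevenagel condensation) takes up the homoprenyl Grignard reagent A5 at C10 under copper catalysis. A one-electron oxidant then turns the malonate enolate into a C6 radical, which closes 5-exo onto the trisubstituted alkene; oxidation of the tertiary radical gives the isopropenyl compound A3.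
- In its favour: the whole spiro cyclopentane is reached from 3 in two operations without diazo compounds; both C1 and C5 are present at the ester level; no alkene geometry has to be controlled because C6 carries two identical groups.
- Against it: the conjugate addition must build the quaternary C10 on a shielded β,β-disubstituted acceptor. C7 is formed irreversibly with no adjacent carbonyl to correct it. The two esters, which differ only in their relation to C7, must later be told apart when the unsymmetrical C2–C3–C4 unit is attached, and that choice fixes C6.
- Comparison: it is better on step count, reagent safety and the geometry question; equal on the facial control at C10 (attack anti to C16 in both); weaker on C7 and C6, where the chosen plan has an equilibration and a stepwise introduction of C1 and C5.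

Alternative 3: The cut is C6–C7 with C6 as a carbon of an aromatic ring A.
- Forward: the resorcinol-type arene A7, already bonded through C6 to the quaternary C10 and carrying an epoxide on the C9–C8–C7 tether, is deprotonated. The phenoxide carbon opens the epoxide at C7 (5-exo, inversion at C7) to give the dearomatised A6, in which the future isopropyl carbon is still a carbinol.
- In its favour: ring A arrives complete with its oxygens and the methoxy group already in the right place; C7 is set stereospecifically from an epoxide whose configuration can be chosen by the reagent; O-alkylation would need a seven-membered ring, so C-alkylation is favoured.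
- Against it: A7 needs a hexasubstituted arene on the quaternary C10, syn to C16, at a tertiary position prone to cationic rearrangement of the pinane. C6 becomes stereogenic only when C4 rather than C2 is later methylated, a choice between two nearly equivalent carbons. The carbinol must also be deoxygenated.
- Comparison: it is better on the origin of ring A (no late choice between two enol oxygens) and on C7; weaker on C10 and C6; step count is at best comparable.

Key step: step 8

Remark: the C6 arm is carried as a tert-butyldiphenylsilyl ether rather than a benzyl ether (skeleton unchanged), because the bulky, weakly basic oxygen should not react with the ketene or ZnCl2 and the group is lost in step 10 without a separate step.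
Remark: the alkene of 8 must be Z (arm cis to C15); only then does the suprafacial cycloaddition place the arm of 11 cis to C15, so that equilibration puts isopropyl cis to C11.
Remark: step 2 is assumed to give both geometrical isomers in separable form; only the Z isomer is carried on.
Remark: 22, 23 and all reagents are assumed to be commercial.

## Steps

Step 1
Reactants: 1 (1R,5R)-(+)-β-pinene
Product: 3 (1S,5R)-(−)-nopinone, (1S,5R)-6,6-dimethylbicyclo[3.1.1]heptan-2-one, via secondary ozonide 2 (not isolated)
Conditions: O3, CH2Cl2, −78 °C; then Me2S, −78 → 25 °C
Reagents that add atoms: ozone, [O-][O+]=O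
Why: Ozonolysis of the 1,1-disubstituted alkene with reductive work-up removes the exocyclic CH2 as formaldehyde and leaves the C10 ketone; the neutral conditions spare the cyclobutane and the bridgehead stereocentres are untouched.

Step 2
Reactants: 3 nopinone; 4 triethyl phosphonoacetate
Product: 6 ethyl (Z)-2-[(1S,5R)-6,6-dimethylbicyclo[3.1.1]heptan-2-ylidene]acetate (ester group cis to the bridgehead carbon C15), via sodium phosphonate carbanion 5 (not isolated)
Conditions: NaH, THF, 0 °C; then 3, 0 → 65 °C; chromatographic separation of the geometrical isomers
Reagents that add atoms: none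
Why: Horner–Wadsworth–Emmons olefination forms C10=C6 and brings in C1; both geometrical isomers should form because allylic strain toward the in-plane C15–H and toward the C11 methylene is similar. Only the Z isomer is carried on, since step 5 turns this geometry into the C6 configuration on which the equilibration of C7 depends.

Step 3
Reactants: 6 (Z)-ester
Product: 7 (Z)-2-[(1S,5R)-6,6-dimethylbicyclo[3.1.1]heptan-2-ylidene]ethanol
Conditions: iBu2AlH (2.2 equiv), CH2Cl2, −78 → 0 °C; aqueous Rochelle salt
Reagents that add atoms: none
Why: 1,2-Reduction of the conjugated ester by the aluminium hydride gives the allylic alcohol; the double bond is not touched, so the Z geometry is kept.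

Step 4
Reactants: 7 (Z)-allylic alcohol
Product: 8 tert-butyl{[(Z)-2-((1S,5R)-6,6-dimethylbicyclo[3.1.1]heptan-2-ylidene)ethyl]oxy}diphenylsilane
Conditions: t-BuPh2SiCl, imidazole, CH2Cl2, 25 °C
Reagents that add atoms: tert-butyl(chloro)diphenylsilane, CC(C)(C)[Si](Cl)(c1ccccc1)c1ccccc1
Why: Silylation of the primary alcohol; the hindered silyl ether oxygen should neither be acylated under ZnCl2 nor enter a zwitterionic [3,3] pathway with the ketene.

Step 5
Reactants: 8 (Z)-allylic silyl ether; 9 trichloroacetyl chloride
Product: 11 spiro α,α-dichlorocyclobutanone (C10 spiro; C9 = CCl2 anti to the CMe2 bridge; C8 = C=O; C6 syn to the bridge, bearing H and the silyloxymethyl arm cis to C15), via dichloroketene 10 (not isolated)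
Conditions: activated Zn (Zn–Cu couple), 9 added slowly, Et2O/1,2-dimethoxyethane, 25–35 °C
Reagents that add atoms: none
Why: Zinc converts 9 into dichloroketene, which adds to the trisubstituted alkene in a thermal ketene–alkene [2+2] cycloaddition: the carbonyl carbon bonds to the less substituted C6 and the CCl2 carbon to C10, from the face anti to the CMe2 bridge, so C10 is set with C9 anti and C6 syn to C16. The addition is suprafacial on the alkene, so the Z geometry places the arm cis to C15; dimethoxyethane ties up ZnCl2.

Step 6
Reactants: 12 isobutyraldehyde
Product: 13 isobutyraldehyde p-toluenesulfonylhydrazone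
Conditions: TsNHNH2, MeOH, 0 → 25 °C
Reagents that add atoms: p-toluenesulfonyl hydrazide, Cc1ccc(cc1)S(=O)(=O)NN
Why: Condensation of the aldehyde with the sulfonyl hydrazide gives a crystalline, storable precursor of the diazoalkane.

Step 7
Reactants: 13 tosylhydrazone
Product: 15 1-diazo-2-methylpropane (cold ethereal solution, used at once), via tosylhydrazone sodium salt 14 (not isolated)
Conditions: NaOMe, MeOH, 25 °C; evaporation to dryness; 90–120 °C, 0.1 mmHg, distillate trapped at −78 °C and taken up in Et2O
Reagents that add atoms: none
Why: Bamford–Stevens decomposition of the dry salt under vacuum expels sulfinate; the volatile diazoalkane distils out of the hot zone as it forms, before it can lose nitrogen.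

Step 8
Reactants: 11 spiro dichlorocyclobutanone; 15 1-diazo-2-methylpropane (1.5–2 equiv)
Product: 16 spiro 2,2-dichlorocyclopentanone (C9 = CCl2, C8 = C=O, C7 bearing isopropyl trans to the C6 arm and cis to C11)
Conditions: Et2O, −78 → 0 °C; excess 15 quenched with AcOH
Reagents that add atoms: none
Why: The nucleophilic diazo carbon adds to the C8 carbonyl, activated by ring strain and the two α-chlorines, from the face opposite the C6 arm, giving a diazonium alkoxide. As nitrogen leaves, the C6–C8 bond migrates to the diazonium carbon with retention at C6, forming C6–C7 beside the C7–C8 bond made in the addition; the electron-poor CCl2 carbon C9 migrates poorly, so insertion occurs on the C6 side only. The closest known reaction type is the regioselective homologation of α,α-dichlorocyclobutanones with diazomethane or diazoethane to 2,2-dichlorocyclopentanones. The five-membered ring arises by ring enlargement through a 1,2-shift, not by end-to-end cyclisation, so no exo or endo mode applies; loss of N2 and relief of four-ring strain drive it. The new stereocentre C7 should form trans to the C6 arm because migration proceeds through the rotamer that keeps isopropyl away from the arm, and since C7–H is acidic the centre is in any case put under thermodynamic control in step 9. The step needs site selectivity (secured by the chlorines), a single homologation (16 is unstrained and more hindered than 11) and migration rather than epoxide closure (favoured by strain release).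

Step 9
Reactants: 16 spiro dichlorocyclopentanone
Product: 17 spiro cyclopentanone (C9 = CH2; isopropyl on C7 trans to the C6 arm)
Conditions: Zn dust, AcOH, 25 → 60 °C; then NaOMe (cat.), MeOH/THF, 25 °C
Reagents that add atoms: none
Why: Zinc reduces both α-C–Cl bonds through zinc enolates that acetic acid protonates; the catalytic base then equilibrates C7, the only epimerisable centre (C6 is β to the carbonyl), to the arrangement with isopropyl trans to the vicinal arm and cis to C11.

Step 10
Reactants: 17 spiro cyclopentanone
Product: 19 primary alcohol (C8 = CH2; CH2OH on C6 cis to C15; isopropyl on C7 trans to it), via hydrazone 18 (not isolated)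
Conditions: N2H4·H2O, KOH, diethylene glycol, 130 °C; then removal of water, 200 °C
Reagents that add atoms: none
Why: Wolff–Kishner reduction (Huang–Minlon modification) converts the C8 carbonyl into CH2 via the hydrazone; C7 is already in its stable configuration, so the base cannot harm it. Hot KOH in glycol also cleaves the silyl ether, freeing the arm for oxidation.

Step 11
Reactants: 19 primary alcohol
Product: 20 carboxylic acid (C1 = CO2H on C6)
Conditions: 2,2,6,6-tetramethylpiperidin-1-oxyl (cat.), NaOCl (cat.), NaClO2, MeCN/phosphate buffer (pH 6.7), 35 °C
Reagents that add atoms: sodium chlorite, [Na+].[O-]Cl=O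
Why: Oxoammonium oxidation to the aldehyde and chlorite oxidation to the acid; the rest of the molecule is saturated hydrocarbon, and any epimerisation at C6 is irrelevant because C6 is made planar in step 15.

Step 12
Reactants: 20 carboxylic acid
Product: 21 methyl ester (C1 = CO2Me on C6)
Conditions: MeI, K2CO3, HCONMe2, 25 °C
Reagents that add atoms: iodomethane, CI
Why: O-Alkylation of the carboxylate is insensitive to the steric shielding that would slow acid-catalysed esterification of this α-branched acid.

Step 13
Reactants: 22 tert-butyl isobutyrate; 23 propionyl chloride
Product: 25 tert-butyl 2,2-dimethyl-3-oxopentanoate, via lithium enolate 24 (not isolated)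
Conditions: LiN(iPr)2, THF, −78 °C; then 23, −78 → 0 °C
Reagents that add atoms: none
Why: C-Acylation of a fully substituted lithium ester enolate by an acid chloride (crossed Claisen-type acylation); the product has no hydrogen between its carbonyl groups and cannot quench the enolate.

Step 14
Reactants: 25 tert-butyl keto ester
Product: 27 2,2-dimethyl-3-oxopentanoyl chloride, via keto acid 26 (not isolated)
Conditions: CF3CO2H, CH2Cl2, 0 → 20 °C; evaporation below 25 °C; (COCl)2, HCONMe2 (cat.), CH2Cl2, 0 °C
Reagents that add atoms: oxalyl chloride, ClC(=O)C(Cl)=O
Why: Acidolysis of the tert-butyl ester (loss of isobutene), then chloroiminium-mediated conversion of the acid into the chloride; the β-keto acid is kept cold and not isolated because it can decarboxylate, and the chloride cannot form a ketene since C4 bears no hydrogen.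

Step 15
Reactants: 21 methyl ester; 27 acid chloride (1.5 equiv)
Product: 29 β-keto ester with quaternary C6 (CO2Me = C1 cis to isopropyl; 2,2-dimethyl-3-oxopentanoyl group = C5 to C2 trans to isopropyl), via lithium enolate 28 (not isolated)
Conditions: LiN(iPr)2, THF, −78 → −30 °C; then 27, −78 → 0 °C
Reagents that add atoms: none
Why: Deprotonation makes C6 planar and the lithium ester enolate is C-acylated by the acid chloride. The electrophile should approach the face opposite the vicinal isopropyl group (that face carries only the C7 hydrogen and C15; the other carries isopropyl and C11), which sets the quaternary C6 with C5 trans and C1 cis to isopropyl.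

Step 16
Reactants: 29 β-keto ester
Product: 30 ring A triketone in its enol form (O-desmethyl target)
Conditions: KN(SiMe3)2 (1.5 equiv), THF, −78 → 0 °C; then aqueous HCl
Reagents that add atoms: none
Why: Dieckmann condensation: the ethyl CH2 (C2) is the only acidic position of 29, its enolate attacks the C1 ester in a 6-exo-trig closure, and deprotonation of the new 1,3-diketone by the released methoxide drives the reaction. The non-nucleophilic base avoids retro-Claisen cleavage at C6 and C4.

Step 17
Reactants: 30 triketone enol
Product: 31 target, CNP0307059.1
Conditions: Me3SiCHN2, MeOH/toluene, 0 → 25 °C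
Reagents that add atoms: trimethylsilyldiazomethane, C[Si](C)(C)C=[N+]=[N-]
Why: The acidic enol protonates the diazo reagent and the resulting methyldiazonium species alkylates oxygen rather than C2. The C3 oxygen, beside the C4 methyls, is more accessible than the C1 oxygen next to the spiro carbon C6 with its isopropyl and pinane neighbours, so the C3 methyl ether should prevail.

## Compound list

1 | (1R,5R)-(+)-β-pinene | C=C1CC[C@@H]2C[C@H]1C2(C)C | starting material
2 | secondary ozonide of 1 (spiro 1,2,4-trioxolane at C10; configuration at the spiro carbon not defined) | C1OOC2(O1)CC[C@@H]1C[C@H]2C1(C)C | intermediate (not isolated)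
3 | (1S,5R)-(−)-nopinone | O=C1CC[C@@H]2C[C@H]1C2(C)C | intermediate
4 | triethyl phosphonoacetate | CCOC(=O)CP(=O)(OCC)OCC | starting material
5 | sodium salt of 4 (phosphonate carbanion) | CCOC(=O)[CH-]P(=O)(OCC)OCC.[Na+] | intermediate (not isolated)
6 | ethyl (Z)-2-[(1S,5R)-6,6-dimethylbicyclo[3.1.1]heptan-2-ylidene]acetate, ester cis to bridgehead C15 | CCOC(=O)/C=C1/CC[C@@H]2C[C@H]1C2(C)C | intermediate
7 | (Z)-2-[(1S,5R)-6,6-dimethylbicyclo[3.1.1]heptan-2-ylidene]ethanol | OC/C=C1/CC[C@@H]2C[C@H]1C2(C)C | intermediate
8 | tert-butyldiphenylsilyl ether of 7 | CC(C)(C)[Si](OC/C=C1/CC[C@@H]2C[C@H]1C2(C)C)(c1ccccc1)c1ccccc1 | intermediate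
9 | trichloroacetyl chloride | ClC(=O)C(Cl)(Cl)Cl | starting material
10 | dichloroketene | ClC(Cl)=C=O | intermediate (not isolated)
11 | spiro α,α-dichlorocyclobutanone: 2′,2′-dichloro-4′-[(tert-butyldiphenylsilyloxy)methyl]-6,6-dimethylspiro[bicyclo[3.1.1]heptane-2,1′-cyclobutan]-3′-one, C9 anti and C6 syn to the CMe2 bridge, arm on C6 cis to C15 | O=C1C(Cl)(Cl)[C@@]2(CC[C@@H]3C[C@H]2C3(C)C)[C@@H]1CO[Si](c1ccccc1)(c1ccccc1)C(C)(C)C | intermediate (key-step precursor)
12 | isobutyraldehyde | CC(C)C=O | starting material
13 | isobutyraldehyde p-toluenesulfonylhydrazone | CC(C)C=NNS(=O)(=O)c1ccc(C)cc1 | intermediate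
14 | sodium salt of 13 | CC(C)C=N[N-]S(=O)(=O)c1ccc(C)cc1.[Na+] | intermediate (not isolated)
15 | 1-diazo-2-methylpropane | CC(C)C=[N+]=[N-] | intermediate
16 | spiro 2,2-dichlorocyclopentanone: 2′,2′-dichloro-5′-[(tert-butyldiphenylsilyloxy)methyl]-4′-isopropyl-6,6-dimethylspiro[bicyclo[3.1.1]heptane-2,1′-cyclopentan]-3′-one, arm on C6 cis to C15, isopropyl on C7 trans to the arm | O=C1C(Cl)(Cl)[C@@]2(CC[C@@H]3C[C@H]2C3(C)C)[C@H](CO[Si](c3ccccc3)(c3ccccc3)C(C)(C)C)[C@H]1C(C)C | intermediate (key-step product)
17 | dechlorinated spiro cyclopentanone, same configuration as 16 | O=C1C[C@@]2(CC[C@@H]3C[C@H]2C3(C)C)[C@H](CO[Si](c3ccccc3)(c3ccccc3)C(C)(C)C)[C@H]1C(C)C | intermediate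
18 | hydrazone of 17 | NN=C1C[C@@]2(CC[C@@H]3C[C@H]2C3(C)C)[C@H](CO[Si](c3ccccc3)(c3ccccc3)C(C)(C)C)[C@H]1C(C)C | intermediate (not isolated)
19 | primary alcohol: [3′-isopropyl-6,6-dimethylspiro[bicyclo[3.1.1]heptane-2,1′-cyclopentan]-2′-yl]methanol, CH2OH on C6 cis to C15, isopropyl trans to it | C1C[C@@]2(CC[C@@H]3C[C@H]2C3(C)C)[C@H](CO)[C@H]1C(C)C | intermediate
20 | carboxylic acid corresponding to 19 (C1 = CO2H) | C1C[C@@]2(CC[C@@H]3C[C@H]2C3(C)C)[C@H](C(=O)O)[C@H]1C(C)C | intermediate
21 | methyl ester of 20 | C1C[C@@]2(CC[C@@H]3C[C@H]2C3(C)C)[C@H](C(=O)OC)[C@H]1C(C)C | intermediate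
22 | tert-butyl isobutyrate | CC(C)C(=O)OC(C)(C)C | starting material
23 | propionyl chloride | CCC(=O)Cl | starting material
24 | lithium enolate of 22 | CC(C)=C([O-])OC(C)(C)C.[Li+] | intermediate (not isolated)
25 | tert-butyl 2,2-dimethyl-3-oxopentanoate | CCC(=O)C(C)(C)C(=O)OC(C)(C)C | intermediate
26 | 2,2-dimethyl-3-oxopentanoic acid | CCC(=O)C(C)(C)C(=O)O | intermediate (not isolated)
27 | 2,2-dimethyl-3-oxopentanoyl chloride | CCC(=O)C(C)(C)C(=O)Cl | intermediate
28 | lithium enolate of 21 (C6 planar) | C1C[C@@]2(CC[C@@H]3C[C@H]2C3(C)C)C(=C([O-])OC)[C@H]1C(C)C.[Li+] | intermediate (not isolated)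
29 | β-keto ester with quaternary C6: CO2Me (C1) cis and the 2,2-dimethyl-3-oxopentanoyl group (C5) trans to isopropyl | C1C[C@@]2(CC[C@@H]3C[C@H]2C3(C)C)[C@](C(=O)OC)(C(=O)C(C)(C)C(=O)CC)[C@H]1C(C)C | intermediate
30 | ring A triketone, enol form (O-desmethyl target) | OC1=C(C)C(=O)[C@@]2(C(=O)C1(C)C)[C@@H](C(C)C)CC[C@@]21CC[C@@H]2C[C@H]1C2(C)C | intermediate
31 | CNP0307059.1 | COC1=C(C)C(=O)[C@@]2(C(=O)C1(C)C)[C@@H](C(C)C)CC[C@@]21CC[C@@H]2C[C@H]1C2(C)C | target

## Step count and least certain steps

Total: 17 steps. Longest linear sequence: 13 steps (1–5, 8–12, 15–17); steps 6–7 and 13–14 are side branches.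

**Step 8 (key step).** What may go wrong: the branched diazoalkane may be lost through 1,2-hydrogen shift and azine formation before it adds to a carbonyl shielded by CCl2 and the substituted C6, and the diazonium alkoxide may close to an epoxide instead of rearranging. Fallback, from 11 back to 17:
- ring enlargement of 11 with diazomethane (Et2O, 0 °C), the parent reaction of this class, gives the 2,2-dichlorocyclopentanone with unsubstituted C7 F1;
- because C9 has no hydrogen, enolisation can only go toward C7, so TiCl4/Et3N and acetone give the C7 aldol adduct F2;
- dehydration (MeSO2Cl, Et3N) gives the 2,2-dichloro-5-isopropylidene ketone F3;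
- Zn/AcOH removes the chlorines to give the isopropylidene ketone F4;
- hydrogenation (H2, Pd on carbon) and NaOMe equilibration give 17.

**Step 2.** What may go wrong: the two geometrical isomers may partition unfavourably, since the ester meets similar allylic strain on either side of C10, leaving too little of the Z series. Fallback, from 3 back to 8 with defined geometry:
- 3 is condensed with 2,4,6-triisopropylbenzenesulfonyl hydrazide to the sulfonylhydrazone F5;
- Shapiro reaction (n-BuLi, 2 equiv) gives the C10 vinyllithium F6;
- acylation with 2-(tert-butyldiphenylsilyloxy)-N-methoxy-N-methylacetamide gives the enone F7;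
- Corey–Bakshi–Shibata reduction ((S)-1-methyl-3,3-diphenyltetrahydro-1H,3H-pyrrolo[1,2-c][1,3,2]oxazaborole (cat.), BH3·SMe2, the catalyst enantiomer chosen for the S carbinol) gives the (S)-allylic alcohol F8;
- Mitsunobu reaction with 2-nitrobenzenesulfonyl hydrazide (PPh3, diethyl azodicarboxylate, −30 °C) gives, with inversion, the N-allyl-N-sulfonylhydrazine F9;
- on warming F9 loses the sulfinic acid to give the monoalkyl diazene F10, whose retro-ene loss of N2 delivers hydrogen to C11 on the face anti to the CMe2 bridge. From the S carbinol this places the silyloxymethyl group anti to C11, that is cis to C15, and gives 8.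

**Step 15.** What may go wrong: C–C bond formation may fail between the fully substituted enolate carbon C6 (flanked by quaternary C10 and C7) and a carbonyl beside CMe2, with proton transfer from the CH2 group of 27 or O-acylation taking over. Attack syn to isopropyl is a second risk, because the anti face is also shielded by C15. Fallback, from 19 back to 30, making the crowded bond intramolecularly:
- 19 is oxidised with Dess–Martin periodinane to the aldehyde F11;
- methyl 2,2-dimethyl-3-oxopentanoate F12 (made like 25 from methyl isobutyrate and 23) is deprotonated at its ethyl group with LiN(iPr)2 and added to F11, giving the aldol adduct F13;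
- a second Dess–Martin oxidation gives the 1,3-diketone ester F14 (the same compound as A2);
- excess LiN(iPr)2 forms the dianion and the C6 carbanion closes onto the C5 ester anti to isopropyl, giving 30.

**Step 10.** What may go wrong: hydrazone formation at the hindered C8 carbonyl may be incomplete, azine may form, and the silyl ether may be cleaved only partly. Fallback, from 17 back to 19:
- ethane-1,2-dithiol and BF3·OEt2 give the 1,3-dithiolane F15;
- Raney Ni in ethanol gives the deoxygenated silyl ether F16;
- Bu4NF gives 19.

**Step 17.** What may go wrong: methylation may take place at the wrong enol oxygen (C1 instead of C3), because both oxygens flank quaternary carbons. Fallback, from 30 back to 31 under thermodynamic control: 30, or a mixture containing the C1 methyl enol ether F17, is heated with MeOH, HC(OMe)3 and p-toluenesulfonic acid (cat.). The two enol ethers interconvert through the mixed ketal, so the distribution is set by stability (methoxy beside the less encumbered C4) rather than by rate.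

## Further compounds

F1 | step 8 | 2,2-dichlorocyclopentanone with unsubstituted C7 | O=C1C(Cl)(Cl)[C@@]2(CC[C@@H]3C[C@H]2C3(C)C)[C@H](CO[Si](c3ccccc3)(c3ccccc3)C(C)(C)C)C1
F2 | step 8 | C7 aldol adduct with 2-hydroxypropan-2-yl group (C7 configuration not defined) | O=C1C(Cl)(Cl)[C@@]2(CC[C@@H]3C[C@H]2C3(C)C)[C@H](CO[Si](c3ccccc3)(c3ccccc3)C(C)(C)C)C1C(C)(C)O
F3 | step 8 | 2,2-dichloro-5-isopropylidene ketone | O=C1C(Cl)(Cl)[C@@]2(CC[C@@H]3C[C@H]2C3(C)C)[C@H](CO[Si](c3ccccc3)(c3ccccc3)C(C)(C)C)C1=C(C)C
F4 | step 8 | isopropylidene ketone without chlorine | O=C1C[C@@]2(CC[C@@H]3C[C@H]2C3(C)C)[C@H](CO[Si](c3ccccc3)(c3ccccc3)C(C)(C)C)C1=C(C)C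
F5 | step 2 | nopinone 2,4,6-triisopropylbenzenesulfonylhydrazone | CC(C)c1cc(C(C)C)c(c(c1)C(C)C)S(=O)(=O)NN=C1CC[C@@H]2C[C@H]1C2(C)C
F6 | step 2 | C10 vinyllithium, 6,6-dimethylbicyclo[3.1.1]hept-2-en-2-yllithium | [Li]C1=CC[C@@H]2C[C@H]1C2(C)C
F7 | step 2 | enone, 2-(tert-butyldiphenylsilyloxy)-1-(6,6-dimethylbicyclo[3.1.1]hept-2-en-2-yl)ethanone | O=C(CO[Si](c1ccccc1)(c1ccccc1)C(C)(C)C)C1=CC[C@@H]2C[C@H]1C2(C)C
F8 | step 2 | (S)-allylic alcohol | O[C@H](CO[Si](c1ccccc1)(c1ccccc1)C(C)(C)C)C1=CC[C@@H]2C[C@H]1C2(C)C
F9 | step 2 | N-allyl-N-(2-nitrobenzenesulfonyl)hydrazine, inverted at the carbinol carbon | NN([C@@H](CO[Si](c1ccccc1)(c1ccccc1)C(C)(C)C)C1=CC[C@@H]2C[C@H]1C2(C)C)S(=O)(=O)c1ccccc1[N+](=O)[O-]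
F10 | step 2 | monoalkyl diazene | N=N[C@@H](CO[Si](c1ccccc1)(c1ccccc1)C(C)(C)C)C1=CC[C@@H]2C[C@H]1C2(C)C
F11 | step 15 | aldehyde (C1 = CHO on C6) | C1C[C@@]2(CC[C@@H]3C[C@H]2C3(C)C)[C@H](C=O)[C@H]1C(C)C
F12 | step 15 | methyl 2,2-dimethyl-3-oxopentanoate | CCC(=O)C(C)(C)C(=O)OC
F13 | step 15 | aldol adduct (new carbinol and C2 centres not defined) | C1C[C@@]2(CC[C@@H]3C[C@H]2C3(C)C)[C@H](C(O)C(C)C(=O)C(C)(C)C(=O)OC)[C@H]1C(C)C
F14 | step 15 | 1,3-diketone ester (C2 not defined) | C1C[C@@]2(CC[C@@H]3C[C@H]2C3(C)C)[C@H](C(=O)C(C)C(=O)C(C)(C)C(=O)OC)[C@H]1C(C)C
F15 | step 10 | 1,3-dithiolane of 17 | C12(SCCS1)C[C@@]3(CC[C@@H]4C[C@H]3C4(C)C)[C@H](CO[Si](c4ccccc4)(c4ccccc4)C(C)(C)C)[C@H]2C(C)C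
F16 | step 10 | deoxygenated silyl ether | C1C[C@@]2(CC[C@@H]3C[C@H]2C3(C)C)[C@H](CO[Si](c3ccccc3)(c3ccccc3)C(C)(C)C)[C@H]1C(C)C
F17 | step 17 | C1 methyl enol ether, regioisomer of 31 | O=C1C(C)=C(OC)[C@@]2(C(=O)C1(C)C)[C@@H](C(C)C)CC[C@@]21CC[C@@H]2C[C@H]1C2(C)C
A1 | alternative 1 | O-desmethyl target, identical with 30 | OC1=C(C)C(=O)[C@@]2(C(=O)C1(C)C)[C@@H](C(C)C)CC[C@@]21CC[C@@H]2C[C@H]1C2(C)C
A2 | alternative 1 | open-chain 1,3-diketone ester with C6–H | C1C[C@@]2(CC[C@@H]3C[C@H]2C3(C)C)[C@H](C(=O)C(C)C(=O)C(C)(C)C(=O)OC)[C@H]1C(C)C
A3 | alternative 2 | spiro cyclopentane gem-diester with isopropenyl on C7 | COC(=O)C1(C(=O)OC)[C@@H](C(C)=C)CC[C@@]12CC[C@@H]3C[C@H]2C3(C)C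
A4 | alternative 2 | dimethyl 2-[(1S,5R)-6,6-dimethylbicyclo[3.1.1]heptan-2-ylidene]malonate | COC(=O)C(C(=O)OC)=C1CC[C@@H]2C[C@H]1C2(C)C
A5 | alternative 2 | homoprenyl Grignard reagent, (4-methylpent-3-en-1-yl)magnesium bromide | CC(C)=CCC[Mg]Br
A6 | alternative 3 | spiro cyclohexadienone enol with C7 dimethylcarbinol | COC1=C(C)C(=O)C2(C(O)=C1C)[C@@H](C(C)(C)O)CC[C@@]21CC[C@@H]2C[C@H]1C2(C)C
A7 | alternative 3 | resorcinol-type arene on C10 with tethered trisubstituted epoxide | CC1(C)O[C@H]1CC[C@@]2(CC[C@@H]3C[C@H]2C3(C)C)c1c(O)c(C)c(OC)c(C)c1O
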